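Assumption: chain atoms are numbered C1 (lactone carbonyl) to C27 (methyl on the nitrogen-bearing carbon C26), with methyl branches on C5, C8, C19, C22 and C24; compound 7 is taken as the commercially supplied (4R,6S) statin side-chain aldehyde.

## Structural features

Superstolide A is a 16-membered macrolactone (C1–C8, C17–C23 and the oxygen on C23) fused across the C8–C17 bond to a cis-decalin made of cyclohexane ring A (C9–C14) and cyclohexene ring B (C8, C9, C14, C15=C16, C17). Ring B carries four contiguous stereocentres, the quaternary C8 (methyl plus the C7 vinyl carbon), C9, C14 and C17. The four carbon substituents C7, C10, C13 and C18 lie on one face, so the ring fusion is cis and the macrocycle bridges C8 and C17 in a cis sense. Ring A holds a syn-1,3 dioxygen pattern (C11 methyl ether, C13 primary carbamate). The macrocycle contains a (2E,4Z,6E)-trienoate ending at C8 and an (18E,20E)-diene starting at C17, and the side chain C22–C26 is a stereopentad (methyl, lactone oxygen, methyl, hydroxyl, acetamide; anti, syn, anti, anti). Fragile points are the 4Z-trienoate (isomerisation, 6π-electrocyclisation on strong heating), the doubly allylic C17–H, the base-labile carbamate and lactone, and any oxygen at C13 while it is still allylic to a polyene. The real difficulty is the C8/C9/C14/C17 array, with its quaternary centre shared by decalin and macrocycle, and its absolute configuration relative to the remote C22–C26 array. The key step exploits the fact that ring B is a cyclohexene whose C15=C16 bond lies opposite the C8–C9 bond: a retro-[4+2] cut of C8–C17 and C9–C14 removes at once the bond shared with the 16-membered ring and the bond shared with ring A. What remains is a 24-membered macrolactone in which a C14–C17 diene and a C8=C9 dienophile are joined by the four-carbon tether C10–C13.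

## Logic of the disconnections

44 back to 40 (through 43 and 41). Cut: the carbamoyl C–O13 bond, the Si–O13 bond and the two bonds from O25 and N26 to an isopropylidene carbon. Reason: a primary carbamate that is allylic to a tetraene would not survive strong base or zerovalent palladium, and a free amide N–H next to the future C23 aldehyde would form a hemiaminal. Gain: the late intermediates carry only a silyl ether and an N,O-acetal. Demand: three orthogonal unmaskings in the order fluoride, carbamoylation, mild aqueous acid.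

40 back to 39 (key). Cut: C8–C17 and C9–C14. Reason: one cycloaddition closes ring B, ring A and the 16-membered lactone and sets C8, C9, C14 and C17 together. Gain: 39 has no carbocycle and only the stereocentres that come from two small building blocks. Demand: the forward step must select one diene/dienophile pair, the endo mode and one diene face.

39 back to 38. Cut: C7–C8 (sp2–sp2). Reason: this bond completes the conjugation that activates C8=C9, so no acyclic precursor can cyclise early, and it lies far from every stereocentre. Gain: an open chain with one vinyl iodide and one vinyl stannane. Demand: coupling with retention of the 6E and 8Z geometries at high dilution and ambient temperature.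

38 back to 36 and 6 (through 37). Cut: C2=C3 and the O23–C1 acyl bond. Reason: the hindered C23 hydroxyl is acylated by a small activated acid instead of a polyenoic acid, and the 4Z bond is brought in ready-made. Gain: 6 is a five-carbon piece. Demand: E-selective olefination under base mild enough for a Z enal.

36 (through 35) back to 18 and 34. Cut: C20=C21. Reason: a carbonyl olefination is orthogonal to the vinyl iodide of 18, whereas a cross-coupling here would compete with it. Gain: two fragments of similar size, each with one stereochemical array. Demand: E-selective olefination with a β-branched sulfone and a conjugated aldehyde.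

18 back to 7, 8 and 16 (through 17, 15, 14, 13, 12, 11 and 9). Cut: C18=C19, C8=C9 and C14=C15; no C–C bond at a stereocentre is formed. Reason: 7 already holds C11 and C13 with the right syn configuration, and the six-membered lactone of 11 and 12 tells O11 (methylated) from O13 (held in the ring). Gain: both stereocentres are bought. Demand: Z-selective iodo-olefination of a lactol and chemoselective oxidation of a primary beside a secondary alcohol.

34 back to 19 (through 33, 32, 29, 28, 26, 24, 23 and 21). Cut: C22–C23 and C24–C25. Reason: two reagent-controlled crotylborations build the pentad from the one purchased centre C26. Gain: a four-carbon amino aldehyde. Demand: each crotylboration must give the anti pair with the stated facial sense; the second is matched with Felkin control.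

6 back to 3 and 4, and 3 back to 1. Cut: C5–C6. Reason: the Z geometry comes from a directed trans-hydroalumination and the E-vinyl tin from a symmetrical reagent. Gain: four-carbon and two-carbon starting materials. Demand: coupling at only one tin of 4.

## Other disconnections considered

Alternative 1: The first plan that comes to mind cuts the lactone C1–O23 bond and makes the decalin early. An intramolecular Diels–Alder reaction of a short acyclic triene would give the cis-decalin A1 (C7 as methyl ester, C18 as aldehyde), which is extended at C7 and C18 to the seco acid A2 and closed by macrolactonisation. The chosen plan is preferred for three reasons. In the short triene only C13 can direct the diene face, and nothing enforces the endo mode for a trisubstituted dienophile. Both polyenes would then have to be built on the decalin in a linear sequence. The ring closure must acylate the most hindered hydroxyl of the molecule (C23, flanked by two methyl-bearing carbons) with an activated 4Z-trienoic acid, a reaction type in which Z to E isomerisation is a recognised weakness.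

Alternative 2: Cut the sp2–sp2 bond C19–C20, far from the lactone, after joining all fragments through the ester. The acyclic octaene A3 (C19 boronate, C20 iodide) would undergo the same [4+2] reaction, and an intramolecular Suzuki coupling would then close the 16-membered ring. This uses the same cycloaddition without the conformational constraint of the macrocycle, so the endo mode and the diene face rest on C11/C13 alone. The later cross-coupling would have to close a ring that bridges two adjacent ring carbons, one of them quaternary, which is a more strained closure than forming the flexible 24-membered ring of 39. The step count is not lower.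

Alternative 3: Use an aromatic template for ring A. In tetralin A4, C9–C14 form a resorcinol-type arene, and C8 and C17 are set beforehand. An all-cis arene hydrogenation with (CAAC)Rh(cod)Cl and H2 would set C9, C11, C13 and C14 in one step to give A5, because H9, H11, H13 and H14 of the target lie on one face. This is attractive for ring A, but hydrogenation must come before every alkene, so the C15=C16 bond and both polyenes have to be installed afterwards. The diene face would be chosen only by the steric difference between methyl and CH2OSi on C8. The macrocycle would still need a separate closure, so the plan is longer and less convergent.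

Key step: step 26

## Steps

Step 1
Reactants: 1 but-2-yn-1-ol
Product: 3 (Z)-3-iodobut-2-en-1-ol, via cyclic vinylalanate 2 (not isolated)
Conditions: NaAlH2(OCH2CH2OMe)2, THF, 0 °C to rt; then I2, THF, −78 to 0 °C
Reagents that add atoms: iodine, II
Why: Hydroxyl-directed trans-hydroalumination of the propargylic alcohol puts aluminium on C3 in a five-membered alanate, and iodinolysis with retention should give the Z iodide whose geometry becomes the 4Z bond of the target.

Step 2
Reactants: 3 (Z)-3-iodobut-2-en-1-ol; 4 (E)-1,2-bis(tributylstannyl)ethene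
Product: 5 (2Z,4E)-3-methyl-5-(tributylstannyl)penta-2,4-dien-1-ol
Conditions: PdCl2(MeCN)2 (5 mol %), DMF, rt; 4 in threefold excess
Reagents that add atoms: none
Why: Stille coupling at one tin of the symmetrical bis-stannane with retention at both partners; the excess of 4 should suppress double coupling.

Step 3
Reactants: 5 (2Z,4E)-3-methyl-5-(tributylstannyl)penta-2,4-dien-1-ol
Product: 6 (2Z,4E)-3-methyl-5-(tributylstannyl)penta-2,4-dienal
Conditions: MnO2, CH2Cl2, rt
Reagents that add atoms: none
Why: Neutral allylic oxidation on MnO2 should leave the vinyl stannane and the Z trisubstituted alkene untouched.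

Step 4
Reactants: 7 tert-butyl 2-[(4R,6S)-6-formyl-2,2-dimethyl-1,3-dioxan-4-yl]acetate; 8 triethyl 4-phosphonocrotonate
Product: 9 tert-butyl 2-[(4R,6S)-6-[(1E,3E)-5-ethoxy-5-oxopenta-1,3-dien-1-yl]-2,2-dimethyl-1,3-dioxan-4-yl]acetate
Conditions: LiN(SiMe3)2, THF, −78 to 0 °C
Reagents that add atoms: none
Why: Vinylogous Horner–Wadsworth–Emmons olefination; the ester-stabilised phosphonate adds reversibly and eliminates to the E alkene, giving the (14E,16E)-dienoate without touching the α-alkoxy centre C13 at low temperature.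

Step 5
Reactants: 9 tert-butyl 2-[(4R,6S)-6-[(1E,3E)-5-ethoxy-5-oxopenta-1,3-dien-1-yl]-2,2-dimethyl-1,3-dioxan-4-yl]acetate
Product: 11 ethyl (2E,4E)-5-[(2S,4R)-4-hydroxy-6-oxooxan-2-yl]penta-2,4-dienoate, via dihydroxy acid 10 (not isolated)
Conditions: CF3CO2H, CH2Cl2, H2O (1 equiv), rt
Reagents that add atoms: none
Why: Acid cleaves the acetonide and the tert-butyl ester and the C13 hydroxyl closes the six-membered lactone onto C9 (statin-type lactonisation), which masks C9 and O13 together and leaves only the C11 hydroxyl free; the electron-poor dienoate disfavours ionisation at allylic C13.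

Step 6
Reactants: 11 ethyl (2E,4E)-5-[(2S,4R)-4-hydroxy-6-oxooxan-2-yl]penta-2,4-dienoate
Product: 12 ethyl (2E,4E)-5-[(2S,4R)-4-methoxy-6-oxooxan-2-yl]penta-2,4-dienoate
Conditions: Me3OBF4, 1,8-bis(dimethylamino)naphthalene, CH2Cl2, 0 °C to rt
Reagents that add atoms: trimethyloxonium tetrafluoroborate, C[O+](C)C.F[B-](F)(F)F
Why: Meerwein-salt O-methylation under non-basic conditions, so neither β-elimination of the β-oxy lactone nor alkoxide addition to the dienoate can compete.

Step 7
Reactants: 12 ethyl (2E,4E)-5-[(2S,4R)-4-methoxy-6-oxooxan-2-yl]penta-2,4-dienoate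
Product: 13 (4R,6S)-6-[(1E,3E)-5-hydroxypenta-1,3-dien-1-yl]-4-methoxyoxan-2-ol (anomeric mixture)
Conditions: i-Bu2AlH (4.5 equiv), CH2Cl2, −78 °C; aqueous potassium sodium tartrate work-up
Reagents that add atoms: none
Why: Hydride reduction at low temperature should stop at the lactol (stable tetrahedral aluminate) while the conjugated ethyl ester is reduced in 1,2-fashion to the dienol; C9 then has the aldehyde oxidation level.

Step 8
Reactants: 13 (4R,6S)-6-[(1E,3E)-5-hydroxypenta-1,3-dien-1-yl]-4-methoxyoxan-2-ol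
Product: 14 (2E,4E,6S,8S,10Z)-11-iodo-8-methoxydodeca-2,4,10-triene-1,6-diol
Conditions: [Ph3PCH(I)CH3]I (preformed), NaN(SiMe3)2, THF, −78 °C; then 13, −78 to −20 °C
Reagents that add atoms: (1-iodoethyl)triphenylphosphonium iodide, CC(I)[P+](c1ccccc1)(c1ccccc1)c1ccccc1.[I-]
Why: Stork–Zhao-type Wittig olefination of the open hydroxy-aldehyde form of the lactol with the unstabilised α-iodo ylide; the kinetically favoured cis-oxaphosphetane puts iodine cis to C10 (8Z vinyl iodide), ring opening frees the C13 hydroxyl, and excess ylide covers the two O–H groups.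

Step 9
Reactants: 14 (2E,4E,6S,8S,10Z)-11-iodo-8-methoxydodeca-2,4,10-triene-1,6-diol
Product: 15 (2E,4E,6S,8S,10Z)-6-hydroxy-11-iodo-8-methoxydodeca-2,4,10-trienal
Conditions: TEMPO (10 mol %), PhI(OAc)2, CH2Cl2, rt
Reagents that add atoms: none
Why: Oxoammonium oxidation is selective for the primary dienylic alcohol over the secondary C13 alcohol and is compatible with the vinyl iodide.

Step 10
Reactants: 15 (2E,4E,6S,8S,10Z)-6-hydroxy-11-iodo-8-methoxydodeca-2,4,10-trienal; 16 2-(triphenylphosphoranylidene)propanal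
Product: 17 (2E,4E,6E,8S,10S,12Z)-8-hydroxy-13-iodo-10-methoxy-2-methyltetradeca-2,4,6,12-tetraenal
Conditions: toluene, 70 °C
Reagents that add atoms: none
Why: Wittig olefination with a formyl-stabilised ylide should give the E trisubstituted C18=C19 bond (methyl cis to C17); the α-branched product enal is much less reactive than the dienal, so a single homologation is expected.

Step 11
Reactants: 17 (2E,4E,6E,8S,10S,12Z)-8-hydroxy-13-iodo-10-methoxy-2-methyltetradeca-2,4,6,12-tetraenal
Product: 18 (2E,4E,6E,8S,10S,12Z)-8-[(tert-butyldimethylsilyl)oxy]-13-iodo-10-methoxy-2-methyltetradeca-2,4,6,12-tetraenal (C8–C20 fragment)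
Conditions: t-BuMe2SiOSO2CF3, 2,6-lutidine, CH2Cl2, −78 °C
Reagents that add atoms: tert-butyldimethylsilyl triflate, CC(C)(C)[Si](C)(C)OS(=O)(=O)C(F)(F)F
Why: Silyl triflate silylation of the secondary C13 alcohol; the ether should survive base, zerovalent palladium and heat and be removed later by fluoride.

Step 12
Reactants: 19 tert-butyl N-[(2R)-1-oxopropan-2-yl]carbamate (N-Boc-D-alaninal)
Product: 21 tert-butyl N-[(2R,3S,4S)-3-hydroxy-4-methylhex-5-en-2-yl]carbamate, via borinate 20 (not isolated)
Conditions: (−)-Ipc2B[(E)-crotyl] [from (+)-α-pinene; freshly prepared solution], THF, −78 °C; then NaOH, H2O2, 0 °C to rt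
Reagents that add atoms: (−)-(E)-crotyldiisopinocampheylborane, C/C=C/CB([C@@H]1C[C@@H]2C[C@H]([C@H]1C)C2(C)C)[C@@H]1C[C@@H]2C[C@H]([C@H]1C)C2(C)C
Why: Brown crotylboration through a closed chair transition state: the E-crotyl unit fixes C24/C25 anti, and the (+)-α-pinene-derived ligands direct attack to the Si face of the aldehyde to give 25S, which is also the Felkin–Anh sense relative to C26.

Step 13
Reactants: 21 tert-butyl N-[(2R,3S,4S)-3-hydroxy-4-methylhex-5-en-2-yl]carbamate
Product: 23 N-[(2R,3S,4S)-3-hydroxy-4-methylhex-5-en-2-yl]acetamide, via ammonium chloride 22 (not isolated)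
Conditions: HCl (4 M in 1,4-dioxane), 0 °C to rt; evaporate; then Ac2O, Et3N, MeOH, 0 °C
Reagents that add atoms: acetic anhydride, CC(=O)OC(C)=O
Why: Acidolysis of the tert-butyl carbamate and N-selective acetylation in methanol (the amine is far more nucleophilic than the hindered secondary alcohol) install the acetamide of the target early.

Step 14
Reactants: 23 N-[(2R,3S,4S)-3-hydroxy-4-methylhex-5-en-2-yl]acetamide
Product: 24 1-[(4R,5S)-5-[(2S)-but-3-en-2-yl]-2,2,4-trimethyl-1,3-oxazolidin-3-yl]ethan-1-one
Conditions: Me2C(OMe)2, BF3·OEt2 (cat.), acetone, rt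
Reagents that add atoms: 2,2-dimethoxypropane, COC(C)(C)OC
Why: Acid-catalysed N,O-acetal formation ties N26 and O25 into an oxazolidine, which removes the amide N–H (no hemiaminal with the coming C23 aldehyde) and protects O25 orthogonally to silyl ethers.

Step 15
Reactants: 24 1-[(4R,5S)-5-[(2S)-but-3-en-2-yl]-2,2,4-trimethyl-1,3-oxazolidin-3-yl]ethan-1-one
Product: 26 (2R)-2-[(4R,5S)-3-acetyl-2,2,4-trimethyl-1,3-oxazolidin-5-yl]propanal, via ozonide 25 (not isolated)
Conditions: O3, CH2Cl2, −78 °C; then PPh3, −78 °C to rt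
Reagents that add atoms: ozone, [O-][O+]=O
Why: Ozonolysis of the only alkene with reductive work-up gives the C23 aldehyde; the α-stereocentre C24 is preserved by using the crude aldehyde at once.

Step 16
Reactants: 26 (2R)-2-[(4R,5S)-3-acetyl-2,2,4-trimethyl-1,3-oxazolidin-5-yl]propanal
Product: 28 1-[(4R,5S)-5-[(2S,3R,4R)-3-hydroxy-4-methylhex-5-en-2-yl]-2,2,4-trimethyl-1,3-oxazolidin-3-yl]ethan-1-one, via borinate 27 (not isolated)
Conditions: (+)-Ipc2B[(E)-crotyl] [from (−)-α-pinene; freshly prepared solution], THF, −78 °C; then NaOH, H2O2, 0 °C to rt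
Reagents that add atoms: (+)-(E)-crotyldiisopinocampheylborane, C/C=C/CB([C@H]1C[C@H]2C[C@@H]([C@@H]1C)C2(C)C)[C@H]1C[C@H]2C[C@@H]([C@@H]1C)C2(C)C
Why: Brown crotylboration via a chair transition state: the E-crotyl unit fixes C22/C23 anti and the (−)-α-pinene-derived ligands direct attack to the Re face to give 23R with C23/C24 syn, which is also the Felkin–Anh sense for the α-methyl aldehyde (matched pairing).

Step 17
Reactants: 28 1-[(4R,5S)-5-[(2S,3R,4R)-3-hydroxy-4-methylhex-5-en-2-yl]-2,2,4-trimethyl-1,3-oxazolidin-3-yl]ethan-1-one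
Product: 29 C20–C27 alkene with C23–OSiEt3 (triethylsilyl ether of 28)
Conditions: Et3SiOSO2CF3, 2,6-lutidine, CH2Cl2, −78 to 0 °C
Reagents that add atoms: triethylsilyl triflate, CC[Si](CC)(CC)OS(=O)(=O)C(F)(F)F
Why: Silylation of the hindered C23 alcohol keeps an alkoxide away from the later sulfonyl carbanion; triethylsilyl is chosen so that it can be removed in the presence of the C13 tert-butyldimethylsilyl ether.

Step 18
Reactants: 29 C20–C27 alkene with C23–OSiEt3
Product: 32 C21–C27 primary alcohol (C21–OH; C23–OSiEt3; C25/C26 N-acetyl N,O-acetonide), via ozonide 30 (not isolated), via aldehyde 31 (not isolated)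
Conditions: O3, CH2Cl2, −78 °C; then NaBH4, MeOH, −78 °C to rt
Reagents that add atoms: ozone, [O-][O+]=O
Why: Ozonolysis followed by borohydride reduction in the same flask removes C20 and gives the C21 alcohol without isolating the epimerisable α-methyl aldehyde.

Step 19
Reactants: 32 C21–C27 primary alcohol
Product: 33 C21–C27 1-phenyl-1H-tetrazol-5-yl sulfide
Conditions: 1-phenyl-1H-tetrazole-5-thiol, PPh3, i-PrO2CN=NCO2i-Pr, THF, 0 °C to rt
Reagents that add atoms: 1-phenyl-1H-tetrazole-5-thiol, Sc1nnnn1-c1ccccc1
Why: Mitsunobu thioetherification at the unhindered primary carbon C21 (SN2; no stereocentre involved).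

Step 20
Reactants: 33 C21–C27 1-phenyl-1H-tetrazol-5-yl sulfide
Product: 34 C21–C27 1-phenyl-1H-tetrazol-5-yl sulfone
Conditions: 3-chloroperbenzoic acid (2.5 equiv), NaHCO3, CH2Cl2, 0 °C to rt
Reagents that add atoms: 3-chloroperbenzoic acid, OOC(=O)c1cccc(Cl)c1
Why: Peracid oxidation of sulfide to sulfone; no alkene is present and the amide and silyl ether are inert.

Step 21
Reactants: 34 C21–C27 1-phenyl-1H-tetrazol-5-yl sulfone; 18 C8–C20 tetraenal
Product: 35 C8–C27 iodo tetraene (8Z,14E,16E,18E,20E; 13-OSiMe2t-Bu; 23-OSiEt3)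
Conditions: KN(SiMe3)2, 1,2-dimethoxyethane, −60 °C; then 18, −60 °C to rt
Reagents that add atoms: none
Why: Julia–Kocienski olefination: addition of the potassium sulfonyl carbanion to the aldehyde, Smiles rearrangement and loss of SO2 and tetrazolate; the anti adduct favoured with this base and solvent leads to the 20E alkene, and the vinyl iodide and C22 should be untouched.

Step 22
Reactants: 35 C8–C27 iodo tetraene
Product: 36 C8–C27 iodo tetraene with free C23 hydroxyl
Conditions: HF·pyridine, pyridine, THF, 0 °C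
Reagents that add atoms: none
Why: Buffered fluoride cleaves the secondary triethylsilyl ether much faster than the secondary tert-butyldimethylsilyl ether, and the pyridine buffer keeps the medium too weakly acidic to ionise the polyenylic C13 ether or open the N,O-acetal.

Step 23
Reactants: 36 C8–C27 iodo tetraene with free C23 hydroxyl
Product: 37 C23 diethylphosphonoacetate of 36
Conditions: (EtO)2P(O)CH2CO2H, N,N'-dicyclohexylcarbodiimide, 4-(dimethylamino)pyridine (cat.), CH2Cl2, 0 °C to rt
Reagents that add atoms: diethylphosphonoacetic acid, OC(=O)CP(=O)(OCC)OCC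
Why: Carbodiimide esterification; diethylphosphonoacetic acid is a small, highly activated acyl donor that should acylate the hindered C23 alcohol without any stereochemical risk.

Step 24
Reactants: 37 C23 diethylphosphonoacetate; 6 (2Z,4E)-3-methyl-5-(tributylstannyl)penta-2,4-dienal
Product: 38 open-chain C1–C27 ester bearing C7–SnBu3 and C8–I
Conditions: LiCl, DBU, MeCN, 0 °C to rt
Reagents that add atoms: none
Why: Horner–Wadsworth–Emmons olefination under Masamune–Roush conditions gives the 2E enoate; the mild base should leave the 4Z bond, the stannane and the vinyl iodide unchanged, and C8=C9 is not yet conjugated, so no cycloaddition can start.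

Step 25
Reactants: 38 open-chain C1–C27 ester bearing C7–SnBu3 and C8–I
Product: 39 24-membered (2E,4Z,6E,8Z,14E,16E,18E,20E)-octaene macrolactone
Conditions: Pd2(dba)3 (20 mol %), AsPh3 (1.6 equiv), i-Pr2NEt, DMF, 25 °C, 0.001 M, slow addition of 38
Reagents that add atoms: none
Why: Intramolecular Stille coupling: oxidative addition of zerovalent palladium into the C8–I bond, transmetalation from the C7 stannane and reductive elimination, all with retention, so 6E and 8Z are carried over; the AsPh3 ligand speeds transmetalation at ambient temperature so that the ring can close below the temperature needed for the cycloaddition.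

Step 26
Reactants: 39 24-membered octaene macrolactone
Product: 40 cis-decalin-fused 16-membered macrolactone (13-OSiMe2t-Bu; C25/C26 N-acetyl N,O-acetonide)
Conditions: toluene (0.005 M), 2,6-di-tert-butyl-4-methylphenol (cat.), 80 °C, argon, dark
Reagents that add atoms: none
Why: Concerted suprafacial [4+2] cycloaddition in which the (14E,16E)-diene C14–C17 adds across the 8Z bond C8=C9, the terminal alkene of the C1–C9 tetraenoate (large LUMO coefficient at C9); the closest known reaction type is the transannular Diels–Alder reaction of macrocyclic trienes. Ring B closes as the new cyclohexene, ring A closes through the C9–C14 bond by six-membered chair-like folding of the C10–C13 tether (the decatriene mode of intramolecular cycloaddition), and the C8–C17 bond contracts the 24-membered ring to the 16-membered lactone. C8/C9 follow from the 8Z geometry (C7 and C10 cis) and C14/C17 from the E,E diene (C13 and C18 cis). The endo placement of C7 and C10 under the diene, required for the rigid trienoate to reach back to C18 and favoured by secondary overlap with the C4–C7 diene unit, puts all four carbon substituents on one face of ring B and makes the ring fusion cis. The diene face is set by the tether: in the chair-like transition state the C11 methoxy group, the C13 silyloxy group and the fully substituted C8 terminus are equatorial and only the slim C15 terminus is axial, whereas attack on the other face forces C8 axial; the C22/C23 centres bias the macrocycle toward the same fold. Periselectivity over the other diene/dienophile pairs in the two tetraenes is secured by the four-atom tether between C9 and C14, the only pairing that closes an unstrained six-membered ring. The temperature is held at 80 °C because the 4Z-triene could electrocyclise at higher temperature.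

Step 27
Reactants: 40 cis-decalin-fused 16-membered macrolactone
Product: 41 C13 alcohol of 40
Conditions: Bu4NF, AcOH, THF, rt to 40 °C
Reagents that add atoms: none
Why: Fluoride desilylation buffered with acetic acid; the lactone and the N-acyl oxazolidine should be stable, and C13 is no longer allylic.

Step 28
Reactants: 41 C13 alcohol of 40
Product: 43 C13 carbamate with C25/C26 N-acetyl N,O-acetonide, via trichloroacetyl carbamate 42 (not isolated)
Conditions: Cl3CC(O)NCO, CH2Cl2, 0 °C; then K2CO3, MeOH, 0 °C
Reagents that add atoms: trichloroacetyl isocyanate, O=C=NC(=O)C(Cl)(Cl)Cl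
Why: Acylation of the C13 alcohol by the highly electrophilic isocyanate and mild methanolysis of the trichloroacetyl group give the primary carbamate; the tertiary amide and the hindered conjugated lactone should not react.

Step 29
Reactants: 43 C13 carbamate with C25/C26 N-acetyl N,O-acetonide
Product: 44 superstolide A
Conditions: AcOH/H2O/THF (3:1:1), 40 °C
Reagents that add atoms: none
Why: Mild aqueous acid hydrolyses the N-acyl N,O-acetal to the C25 alcohol and the C26 acetamide; carbamate, lactone and polyenes are expected to tolerate it.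

## Compound list

1 | but-2-yn-1-ol | CC#CCO | starting material
2 | sodium 2,2-bis(2-methoxyethoxy)-3-methyl-2,5-dihydro-1,2-oxaaluminol-2-uide (cyclic vinylalanate) | CC1=CCO[Al-]1(OCCOC)OCCOC.[Na+] | intermediate
3 | (Z)-3-iodobut-2-en-1-ol | C/C(I)=C/CO | intermediate
4 | (E)-1,2-bis(tributylstannyl)ethene | CCCC[Sn](CCCC)(CCCC)/C=C/[Sn](CCCC)(CCCC)CCCC | starting material
5 | (2Z,4E)-3-methyl-5-(tributylstannyl)penta-2,4-dien-1-ol | OC/C=C(C)\C=C\[Sn](CCCC)(CCCC)CCCC | intermediate
6 | (2Z,4E)-3-methyl-5-(tributylstannyl)penta-2,4-dienal | O=C/C=C(C)\C=C\[Sn](CCCC)(CCCC)CCCC | intermediate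
7 | tert-butyl 2-[(4R,6S)-6-formyl-2,2-dimethyl-1,3-dioxan-4-yl]acetate | CC(C)(C)OC(=O)C[C@H]1C[C@@H](C=O)OC(C)(C)O1 | starting material
8 | triethyl 4-phosphonocrotonate | CCOC(=O)/C=C/CP(=O)(OCC)OCC | starting material
9 | tert-butyl 2-[(4R,6S)-6-[(1E,3E)-5-ethoxy-5-oxopenta-1,3-dien-1-yl]-2,2-dimethyl-1,3-dioxan-4-yl]acetate | CC(C)(C)OC(=O)C[C@H]1C[C@@H](/C=C/C=C/C(=O)OCC)OC(C)(C)O1 | intermediate
10 | (3R,5S,6E,8E)-10-ethoxy-3,5-dihydroxy-10-oxodeca-6,8-dienoic acid | OC(=O)C[C@H](O)C[C@H](O)/C=C/C=C/C(=O)OCC | intermediate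
11 | ethyl (2E,4E)-5-[(2S,4R)-4-hydroxy-6-oxooxan-2-yl]penta-2,4-dienoate | O=C1C[C@H](O)C[C@@H](/C=C/C=C/C(=O)OCC)O1 | intermediate
12 | ethyl (2E,4E)-5-[(2S,4R)-4-methoxy-6-oxooxan-2-yl]penta-2,4-dienoate | O=C1C[C@H](OC)C[C@@H](/C=C/C=C/C(=O)OCC)O1 | intermediate
13 | (4R,6S)-6-[(1E,3E)-5-hydroxypenta-1,3-dien-1-yl]-4-methoxyoxan-2-ol (anomeric mixture) | OC1C[C@H](OC)C[C@@H](/C=C/C=C/CO)O1 | intermediate
14 | (2E,4E,6S,8S,10Z)-11-iodo-8-methoxydodeca-2,4,10-triene-1,6-diol | C/C(I)=C/C[C@H](OC)C[C@H](O)/C=C/C=C/CO | intermediate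
15 | (2E,4E,6S,8S,10Z)-6-hydroxy-11-iodo-8-methoxydodeca-2,4,10-trienal | C/C(I)=C/C[C@H](OC)C[C@H](O)/C=C/C=C/C=O | intermediate
16 | 2-(triphenylphosphoranylidene)propanal | CC(C=O)=P(c1ccccc1)(c1ccccc1)c1ccccc1 | starting material
17 | (2E,4E,6E,8S,10S,12Z)-8-hydroxy-13-iodo-10-methoxy-2-methyltetradeca-2,4,6,12-tetraenal | C/C(I)=C/C[C@H](OC)C[C@H](O)/C=C/C=C/C=C(\C)C=O | intermediate
18 | (2E,4E,6E,8S,10S,12Z)-8-[(tert-butyldimethylsilyl)oxy]-13-iodo-10-methoxy-2-methyltetradeca-2,4,6,12-tetraenal (C8–C20 fragment) | C/C(I)=C/C[C@H](OC)C[C@H](O[Si](C)(C)C(C)(C)C)/C=C/C=C/C=C(\C)C=O | intermediate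
19 | tert-butyl N-[(2R)-1-oxopropan-2-yl]carbamate (N-Boc-D-alaninal) | O=C[C@@H](C)NC(=O)OC(C)(C)C | starting material
20 | diisopinocampheylborinate of 21 | C=C[C@H](C)[C@H](OB([C@@H]1C[C@@H]2C[C@H]([C@H]1C)C2(C)C)[C@@H]1C[C@@H]2C[C@H]([C@H]1C)C2(C)C)[C@@H](C)NC(=O)OC(C)(C)C | intermediate
21 | tert-butyl N-[(2R,3S,4S)-3-hydroxy-4-methylhex-5-en-2-yl]carbamate | C=C[C@H](C)[C@H](O)[C@@H](C)NC(=O)OC(C)(C)C | intermediate
22 | (2R,3S,4S)-3-hydroxy-4-methylhex-5-en-2-aminium chloride | C=C[C@H](C)[C@H](O)[C@@H](C)[NH3+].[Cl-] | intermediate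
23 | N-[(2R,3S,4S)-3-hydroxy-4-methylhex-5-en-2-yl]acetamide | C=C[C@H](C)[C@H](O)[C@@H](C)NC(C)=O | intermediate
24 | 1-[(4R,5S)-5-[(2S)-but-3-en-2-yl]-2,2,4-trimethyl-1,3-oxazolidin-3-yl]ethan-1-one | C=C[C@H](C)[C@@H]1OC(C)(C)N(C(C)=O)[C@@H]1C | intermediate
25 | ozonide (1,2,4-trioxolane) of 24 | C1OC(OO1)[C@H](C)[C@@H]2OC(C)(C)N(C(C)=O)[C@@H]2C | intermediate
26 | (2R)-2-[(4R,5S)-3-acetyl-2,2,4-trimethyl-1,3-oxazolidin-5-yl]propanal | O=C[C@H](C)[C@@H]1OC(C)(C)N(C(C)=O)[C@@H]1C | intermediate
27 | diisopinocampheylborinate of 28 | C=C[C@@H](C)[C@H]([C@H](C)[C@@H]1OC(C)(C)N(C(C)=O)[C@@H]1C)OB([C@H]1C[C@H]2C[C@@H]([C@@H]1C)C2(C)C)[C@H]1C[C@H]2C[C@@H]([C@@H]1C)C2(C)C | intermediate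
28 | 1-[(4R,5S)-5-[(2S,3R,4R)-3-hydroxy-4-methylhex-5-en-2-yl]-2,2,4-trimethyl-1,3-oxazolidin-3-yl]ethan-1-one | C=C[C@@H](C)[C@H]([C@H](C)[C@@H]1OC(C)(C)N(C(C)=O)[C@@H]1C)O | intermediate
29 | triethylsilyl ether of 28 (C20–C27 alkene; C23–OSiEt3; centres as in 28) | C=C[C@@H](C)[C@H]([C@H](C)[C@@H]1OC(C)(C)N(C(C)=O)[C@@H]1C)O[Si](CC)(CC)CC | intermediate
30 | ozonide (1,2,4-trioxolane) of 29 | C1OC(OO1)[C@@H](C)[C@H]([C@H](C)[C@@H]2OC(C)(C)N(C(C)=O)[C@@H]2C)O[Si](CC)(CC)CC | intermediate
31 | C21 aldehyde (C21–C27 chain; C23–OSiEt3; centres as in 28) | O=C[C@@H](C)[C@H]([C@H](C)[C@@H]1OC(C)(C)N(C(C)=O)[C@@H]1C)O[Si](CC)(CC)CC | intermediate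
32 | C21 primary alcohol (C21–C27 chain; C23–OSiEt3; centres as in 28) | OC[C@@H](C)[C@H]([C@H](C)[C@@H]1OC(C)(C)N(C(C)=O)[C@@H]1C)O[Si](CC)(CC)CC | intermediate
33 | C21 1-phenyl-1H-tetrazol-5-yl sulfide (C21–C27 chain; centres as in 28) | C(Sc1nnnn1-c1ccccc1)[C@@H](C)[C@H]([C@H](C)[C@@H]1OC(C)(C)N(C(C)=O)[C@@H]1C)O[Si](CC)(CC)CC | intermediate
34 | C21 1-phenyl-1H-tetrazol-5-yl sulfone (C21–C27 fragment; centres as in 28) | O=S(=O)(C[C@@H](C)[C@H]([C@H](C)[C@@H]1OC(C)(C)N(C(C)=O)[C@@H]1C)O[Si](CC)(CC)CC)c1nnnn1-c1ccccc1 | intermediate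
35 | C8–C27 iodo tetraene (8Z,14E,16E,18E,20E; 8-iodo; 11-OMe; 13-OSiMe2t-Bu; 23-OSiEt3; C25/C26 N-acetyl N,O-acetonide; all centres as in 44) | C/C(I)=C/C[C@H](OC)C[C@H](O[Si](C)(C)C(C)(C)C)/C=C/C=C/C=C(C)/C=C/[C@@H](C)[C@H]([C@H](C)[C@@H]1OC(C)(C)N(C(C)=O)[C@@H]1C)O[Si](CC)(CC)CC | intermediate
36 | C23 alcohol of 35 | C/C(I)=C/C[C@H](OC)C[C@H](O[Si](C)(C)C(C)(C)C)/C=C/C=C/C=C(C)/C=C/[C@@H](C)[C@H]([C@H](C)[C@@H]1OC(C)(C)N(C(C)=O)[C@@H]1C)O | intermediate
37 | C23 diethylphosphonoacetate of 36 | C/C(I)=C/C[C@H](OC)C[C@H](O[Si](C)(C)C(C)(C)C)/C=C/C=C/C=C(C)/C=C/[C@@H](C)[C@H]([C@H](C)[C@@H]1OC(C)(C)N(C(C)=O)[C@@H]1C)OC(=O)CP(=O)(OCC)OCC | intermediate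
38 | open-chain C1–C27 ester: (2E,4Z,6E)-7-stannyl trienoate on O23 and 8Z vinyl iodide | C/C(I)=C/C[C@H](OC)C[C@H](O[Si](C)(C)C(C)(C)C)/C=C/C=C/C=C(C)/C=C/[C@@H](C)[C@H]([C@H](C)[C@@H]1OC(C)(C)N(C(C)=O)[C@@H]1C)OC(=O)/C=C/C=C(C)\C=C\[Sn](CCCC)(CCCC)CCCC | intermediate
39 | 24-membered (2E,4Z,6E,8Z,14E,16E,18E,20E)-octaene macrolactone (11-OMe; 13-OSiMe2t-Bu; C25/C26 N-acetyl N,O-acetonide) | CO[C@@H]1C[C@H](O[Si](C)(C)C(C)(C)C)/C=C/C=C/C=C(C)/C=C/[C@@H](C)[C@H]([C@H](C)[C@@H]2OC(C)(C)N(C(C)=O)[C@@H]2C)OC(=O)/C=C/C=C(C)\C=C\C(C)=C/C1 | intermediate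
40 | cis-decalin-fused 16-membered macrolactone (13-OSiMe2t-Bu; C25/C26 N-acetyl N,O-acetonide; ring centres as in 44) | CO[C@@H]1C[C@H](O[Si](C)(C)C(C)(C)C)[C@@H]2C=C[C@@H]3/C=C(C)/C=C/[C@@H](C)[C@H]([C@H](C)[C@@H]4OC(C)(C)N(C(C)=O)[C@@H]4C)OC(=O)/C=C/C=C(C)\C=C\[C@]3(C)[C@@H]2C1 | intermediate
41 | C13 alcohol of 40 | CO[C@@H]1C[C@H](O)[C@@H]2C=C[C@@H]3/C=C(C)/C=C/[C@@H](C)[C@H]([C@H](C)[C@@H]4OC(C)(C)N(C(C)=O)[C@@H]4C)OC(=O)/C=C/C=C(C)\C=C\[C@]3(C)[C@@H]2C1 | intermediate
42 | C13 N-trichloroacetyl carbamate of 41 | CO[C@@H]1C[C@H](OC(=O)NC(=O)C(Cl)(Cl)Cl)[C@@H]2C=C[C@@H]3/C=C(C)/C=C/[C@@H](C)[C@H]([C@H](C)[C@@H]4OC(C)(C)N(C(C)=O)[C@@H]4C)OC(=O)/C=C/C=C(C)\C=C\[C@]3(C)[C@@H]2C1 | intermediate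
43 | C13 carbamate with C25/C26 N-acetyl N,O-acetonide | CO[C@@H]1C[C@H](OC(N)=O)[C@@H]2C=C[C@@H]3/C=C(C)/C=C/[C@@H](C)[C@H]([C@H](C)[C@@H]4OC(C)(C)N(C(C)=O)[C@@H]4C)OC(=O)/C=C/C=C(C)\C=C\[C@]3(C)[C@@H]2C1 | intermediate
44 | superstolide A | CO[C@@H]1C[C@H](OC(N)=O)[C@@H]2C=C[C@@H]3/C=C(C)/C=C/[C@@H](C)[C@H]([C@H](C)[C@H](O)[C@@H](C)NC(C)=O)OC(=O)/C=C/C=C(C)\C=C\[C@]3(C)[C@@H]2C1 | target

## Step count and least certain steps

Total step count: 29. Longest linear sequence: 18 steps (steps 12–29, from 19); the central branch (steps 4–11, then 21–29) is 17 steps.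

Step 26 (key step). The most likely failure is insufficient facial selectivity: the chair-like fold with C8 equatorial and its diastereofacial alternative differ only in conformational energy, so both cis-fused adducts may form. Two slower side processes are thermal 6π-electrocyclisation of the 4Z-triene and cycloaddition through another diene/dienophile pair, both of which grow with temperature and time. Fallback: move the cycloaddition ahead of ring closure. From 36, intermolecular Stille coupling with 6 (Pd2(dba)3, AsPh3, DMF) gives the open-chain hydroxy tetraenal F1. Its aldehyde-activated tetraene undergoes the same decatriene-type intramolecular Diels–Alder reaction on gentle heating (toluene, 60 °C) to the decalin dienal F2, from which the wanted diastereomer is separated by chromatography. Acylation with diethylphosphonoacetic acid (N,N'-dicyclohexylcarbodiimide) gives the decalin phosphonoacetate F3, and a Horner–Wadsworth–Emmons macrocyclisation at C2=C3 (LiCl, i-Pr2NEt, MeCN, high dilution) closes the 16-membered lactone and rejoins the route at 40.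

Step 25. Oxidative addition into the hindered, trisubstituted Z vinyl iodide may be slow relative to protodestannylation and intermolecular coupling, so oligomerisation at the concentrations needed for a practical rate is the main risk. Fallback: change the ring-closing bond. From 37, an intermolecular Stille coupling with an excess of 6 (no dilution constraint) gives the open-chain phosphonoacetate trienal F4, and an intramolecular Horner–Wadsworth–Emmons reaction (LiCl, i-Pr2NEt, MeCN, high dilution) closes the 24-membered ring at C2=C3 and rejoins the route at 39.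

Step 21. Erosion of E selectivity is the main risk, because conjugated aldehydes add to sulfonyl carbanions less selectively than saturated ones; competing enolisation toward C22 by the carbanion would lower conversion. Fallback: reverse the polarity of the olefination. From 18, NaBH4/CeCl3·7H2O reduction gives the trienol F5, CBr4/PPh3 gives the trienyl bromide F6, and PBu3 gives the tributylphosphonium bromide F7. Its ylide (LiN(SiMe3)2, THF, −78 °C) is combined with aldehyde 31 (isolated by giving step 18 a PPh3 work-up in place of NaBH4) in a Wittig reaction; allylic trialkylphosphonium ylides are E-selective, and the product is 35.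

Step 8. The lactol may open too slowly at −78 °C for the thermally fragile iodo ylide, and prolonged exposure of the β-methoxy aldehyde to base invites β-elimination; lower Z selectivity than with a simple aldehyde is also possible. Fallback: perform the same olefination on a true aldehyde. From 12, AlMe3/MeONHMe·HCl opens the lactone to the hydroxy Weinreb amide F8, t-BuMe2SiOSO2CF3/2,6-lutidine gives the silyl ether F9, and i-Bu2AlH reduces amide and ester to the aldehyde dienol F10. The iodo-Wittig reaction of step 8 then gives the vinyl iodide dienol F11, TEMPO/PhI(OAc)2 gives the dienal F12, and Wittig reaction with 16 rejoins the route at 18.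

## Further compounds

F1 | step 26 | open-chain hydroxy tetraenal (C3 aldehyde; free C23 hydroxyl) | O=C/C=C(C)\C=C\C(C)=C/C[C@H](OC)C[C@H](O[Si](C)(C)C(C)(C)C)/C=C/C=C/C=C(C)/C=C/[C@@H](C)[C@H]([C@H](C)[C@@H]1OC(C)(C)N(C(C)=O)[C@@H]1C)O
F2 | step 26 | decalin dienal (C3 aldehyde; free C23 hydroxyl) | CO[C@@H]1C[C@H](O[Si](C)(C)C(C)(C)C)[C@@H]2C=C[C@H](/C=C(C)/C=C/[C@@H](C)[C@@H](O)[C@H](C)[C@@H]3OC(C)(C)N(C(C)=O)[C@@H]3C)[C@](C)(/C=C/C(C)=C\C=O)[C@@H]2C1
F3 | step 26 | decalin phosphonoacetate (C23 diethylphosphonoacetate of F2) | CO[C@@H]1C[C@H](O[Si](C)(C)C(C)(C)C)[C@@H]2C=C[C@H](/C=C(C)/C=C/[C@@H](C)[C@@H](OC(=O)CP(=O)(OCC)OCC)[C@H](C)[C@@H]3OC(C)(C)N(C(C)=O)[C@@H]3C)[C@](C)(/C=C/C(C)=C\C=O)[C@@H]2C1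
F4 | step 25 | open-chain phosphonoacetate trienal | O=C/C=C(C)\C=C\C(C)=C/C[C@H](OC)C[C@H](O[Si](C)(C)C(C)(C)C)/C=C/C=C/C=C(C)/C=C/[C@@H](C)[C@H]([C@H](C)[C@@H]1OC(C)(C)N(C(C)=O)[C@@H]1C)OC(=O)CP(=O)(OCC)OCC
F5 | step 21 | trienol from 18 (C20 alcohol) | C/C(I)=C/C[C@H](OC)C[C@H](O[Si](C)(C)C(C)(C)C)/C=C/C=C/C=C(\C)CO
F6 | step 21 | trienyl bromide (C20 bromide) | C/C(I)=C/C[C@H](OC)C[C@H](O[Si](C)(C)C(C)(C)C)/C=C/C=C/C=C(\C)CBr
F7 | step 21 | tributylphosphonium bromide (C20 phosphonium salt) | C/C(I)=C/C[C@H](OC)C[C@H](O[Si](C)(C)C(C)(C)C)/C=C/C=C/C=C(\C)C[P+](CCCC)(CCCC)CCCC.[Br-]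
F8 | step 8 | hydroxy Weinreb amide from 12 | CON(C)C(=O)C[C@H](OC)C[C@H](O)/C=C/C=C/C(=O)OCC
F9 | step 8 | silyl ether of F8 | CON(C)C(=O)C[C@H](OC)C[C@H](O[Si](C)(C)C(C)(C)C)/C=C/C=C/C(=O)OCC
F10 | step 8 | aldehyde dienol (C9 aldehyde; C18 alcohol; 13-OSiMe2t-Bu) | O=CC[C@H](OC)C[C@H](O[Si](C)(C)C(C)(C)C)/C=C/C=C/CO
F11 | step 8 | vinyl iodide dienol (8Z iodide; C18 alcohol; 13-OSiMe2t-Bu) | C/C(I)=C/C[C@H](OC)C[C@H](O[Si](C)(C)C(C)(C)C)/C=C/C=C/CO
F12 | step 8 | dienal (8Z iodide; C18 aldehyde; 13-OSiMe2t-Bu) | C/C(I)=C/C[C@H](OC)C[C@H](O[Si](C)(C)C(C)(C)C)/C=C/C=C/C=O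
A1 | alternative 1 | cis-decalin core (C7 methyl ester; C18 aldehyde; 11-OMe; 13-OSiMe2t-Bu) | CO[C@@H]1C[C@H](O[Si](C)(C)C(C)(C)C)[C@@H]2C=C[C@H](C=O)[C@](C)(C(=O)OC)[C@@H]2C1
A2 | alternative 1 | decalin seco acid (C1 acid; free C23 hydroxyl) | CO[C@@H]1C[C@H](O[Si](C)(C)C(C)(C)C)[C@@H]2C=C[C@H](/C=C(C)/C=C/[C@@H](C)[C@@H](O)[C@H](C)[C@@H]3OC(C)(C)N(C(C)=O)[C@@H]3C)[C@](C)(/C=C/C(C)=C\C=C\C(=O)O)[C@@H]2C1
A3 | alternative 2 | acyclic octaene ester (C19 pinacol boronate; C20 iodide) | I/C=C/[C@@H](C)[C@H]([C@H](C)[C@@H]1OC(C)(C)N(C(C)=O)[C@@H]1C)OC(=O)/C=C/C=C(C)\C=C\C(C)=C/C[C@H](OC)C[C@H](O[Si](C)(C)C(C)(C)C)/C=C/C=C/C=C(\C)B1OC(C)(C)C(C)(C)O1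
A4 | alternative 3 | tetralin with resorcinol-type ring A (C16 ketal; C7 and C18 as silyloxymethyl groups) | COc1cc(O[Si](C)(C)C(C)(C)C)c2CC3(OCCO3)[C@H](CO[Si](C)(C)C(C)(C)C)[C@](C)(CO[Si](C)(C)C(C)(C)C)c2c1
A5 | alternative 3 | all-cis hydrogenated decalin from A4 | CO[C@@H]1C[C@H](O[Si](C)(C)C(C)(C)C)[C@@H]2CC3(OCCO3)[C@H](CO[Si](C)(C)C(C)(C)C)[C@](C)(CO[Si](C)(C)C(C)(C)C)[C@@H]2C1
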